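**Retrosynthetic overview**

- The only strategic bond is the aryl–geranyl bond C3'–C1'' on ring B. It is traced back to the O4'–C1'' bond of an aryl geranyl ether through a photochemical 1,3-O→C shift, which fixes the site ortho to O4' and keeps the more nucleophilic ring A out of play.
- The ether comes from (2S)-naringenin 1, masked at O7 as silyl ether 2, and geraniol 3 by Mitsunobu coupling, giving 4.
- Irradiation of 4 gives the C-geranyl phenol 5, which is desilylated in the same flask to the target 6.
- No ring is formed: rings A, B and C and the C2 stereocentre are bought in 1, the 2''E olefin in 3.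

Assumption: (2S)-naringenin (natural, CAS 480-41-1) is bought as the single enantiomer (ee checked by chiral HPLC before use) and geraniol as the pure E isomer.

**Step 1**
Reactants: 1 (2S)-naringenin
Product: 2 (2S)-7-O-(tert-butyldimethylsilyl)naringenin
Conditions: TBSCl (1.05 equiv), imidazole (1.2 equiv), DMF, −20 → 0 °C, 2 h
Reagents that add atoms: tert-butyldimethylsilyl chloride (TBSCl), CC(C)(C)[Si](C)(C)Cl
Why: Silyl ether formation (Corey protocol) goes to O7 because the 7-OH, a vinylogous acid para to C4=O (pKa about 7.5), is the only hydroxyl that imidazole ionises to a useful extent (4'-OH pKa about 10, 5-OH locked in a hydrogen bond to C4=O), and the cold, mild conditions leave the C2 stereocentre alone.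

**Step 2**
Reactants: 2 (2S)-7-O-(tert-butyldimethylsilyl)naringenin, 3 geraniol
Product: 4 (2S)-4'-O-geranyl-7-O-(tert-butyldimethylsilyl)naringenin
Conditions: PPh3 (1.3 equiv), DIAD (1.3 equiv, added last, dropwise), THF, 0 °C, 1 h
Reagents that add atoms: none
Why: Mitsunobu etherification: with O7 masked and the 5-OH chelated, the 4'-OH is the only phenol that enters the redox condensation, the primary allylic alcohol is displaced by SN2 at C1 so the linear skeleton and the 2E olefin are kept, and under near-neutral conditions at 0 °C C2 is not epimerised.

**Step 3**
Reactants: 4 (2S)-4'-O-geranyl-7-O-(tert-butyldimethylsilyl)naringenin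
Product: 6 (2S)-3'-geranylnaringenin, via 7-O-TBS-3'-geranylnaringenin 5 (not isolated)
Conditions: hν 254 nm (low-pressure Hg lamp, FEP-coil flow reactor), degassed MeCN (2 mM), 15 °C; concentrate; then AcOH (1.5 equiv), Bu4NF (1.2 equiv), THF, 0 °C
Reagents that add atoms: none
Why: Proposed new method: a photo-Claisen-type 1,3-O→C geranyl shift on a 5-hydroxyflavanone, in which 254 nm light (the absorption minimum of the 5-hydroxychromanone, whose excited state relaxes harmlessly by intramolecular proton transfer) excites the 4-alkylphenyl ether, the weak O–C1'' bond (about 50 kcal/mol) breaks from the singlet state to a solvent-caged 4'-phenoxyl/geranyl radical pair, and the pair recloses at the only open position next to oxygen, C3' (C1' is blocked, return to oxygen only regenerates 4), through the unhindered primary terminus C1'' of an allyl radical that keeps its 2''E geometry on this timescale, after which the dienone tautomerises to phenol 5 and buffered fluoride removes the silyl group; no phenoxide, enolate or chalcone is formed, so the bought C2 stereocentre is untouched; closest known reaction type: the photo-Claisen rearrangement of simple allyl and prenyl aryl ethers, not yet shown for a geranyl ether or in a flavanone that carries a second, dominant chromophore.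

**Compound list**

1 | (2S)-naringenin, (2S)-5,7-dihydroxy-2-(4-hydroxyphenyl)chroman-4-one | Oc1ccc(cc1)[C@@H]1CC(=O)c2c(O)cc(O)cc2O1 | starting material
2 | (2S)-7-O-(tert-butyldimethylsilyl)naringenin | Oc1ccc(cc1)[C@@H]1CC(=O)c2c(O)cc(O[Si](C)(C)C(C)(C)C)cc2O1 | intermediate
3 | geraniol, (2E)-3,7-dimethylocta-2,6-dien-1-ol | CC(C)=CCC/C(C)=C/CO | starting material
4 | (2S)-4'-O-geranyl-7-O-(tert-butyldimethylsilyl)naringenin | CC(C)=CCC/C(C)=C/COc1ccc(cc1)[C@@H]1CC(=O)c2c(O)cc(O[Si](C)(C)C(C)(C)C)cc2O1 | intermediate
5 | (2S)-7-O-(tert-butyldimethylsilyl)-3'-geranylnaringenin | CC(C)=CCC/C(C)=C/Cc1cc(ccc1O)[C@@H]1CC(=O)c2c(O)cc(O[Si](C)(C)C(C)(C)C)cc2O1 | intermediate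
6 | (2S)-3'-geranylnaringenin, (2S)-2-{3-[(2E)-3,7-dimethylocta-2,6-dienyl]-4-hydroxyphenyl}-5,7-dihydroxychroman-4-one | CC(C)=CCC/C(C)=C/Cc1cc([C@@H]2CC(=O)c3c(O)cc(O)cc3O2)ccc1O | target

**Totals**

Total step count: 3. Longest linear sequence: 3 steps (1 → 2 → 4 → 6).

**Steps most likely to fail**

Step 3, the new photochemical shift, is the weakest. The 5-hydroxychromanone absorbs most of the 254 nm light and only turns it into heat. The excited aryl ether can also pass its energy to that chromophore before the O–C bond breaks. The quantum yield is therefore expected to be far below that of a simple aryl prenyl ether, and long residence times will be needed. Radicals that escape the cage give phenol 2 and geranyl dimers, and coupling through C3'' gives a branched isomer. The fallback uses known chemistry and sets out from 2. Iridium-catalysed ortho C–H borylation ([Ir(OMe)(cod)]2, 4,4'-di-tert-butyl-2,2'-bipyridine, HBpin, THF, 80 °C) is directed by the phenol, which is O-borylated in situ. The two C–H positions of ring A are each flanked by two substituents and stay untouched. This gives (2S)-7-O-TBS-3'-(pinacolboryl)naringenin F1. Geraniol 3 is converted with ClCO2Me and pyridine in CH2Cl2 at 0 °C into geranyl methyl carbonate F2. Suzuki–Miyaura allylation of F1 with F2 under zerovalent palladium (Pd(PPh3)4, THF, 50 °C) needs no added base, because the methoxide released on ionisation activates the boronate. It joins the less hindered allyl terminus to C3' and comes back to the route at 5, which is desilylated as in step 3.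

Step 2, the Mitsunobu etherification, is next. The ion-paired 4'-phenoxide that forms in passing could open ring C through a quinone methide and erode the ee. SN2' attack or betaine-induced loss of the labile 7-O-silyl group would lower the yield. The fallback sets out from 2 and 3. Geraniol 3 is converted with PBr3 in Et2O at −10 °C into geranyl bromide F3. Phenol 2 is then alkylated with F3 and Ag2O in toluene at room temperature, a silver-assisted Williamson etherification that never generates a free phenoxide. It comes back to the route at 4.

Step 1, the selective silylation, is third. If mono-silylation at O7 is not clean, mixtures of 7-O-, 4'-O- and bis-silyl ethers result, and the 7-O-silyl ether may be partly lost on silica. The fallback sets out from 1 and differentiates the two phenols by deprotection instead of protection. Mitsunobu coupling of 1 with 2.2 equiv of geraniol 3 (PPh3, DIAD, THF, 0 °C) gives (2S)-4',7-di-O-geranylnaringenin F4. Pd(PPh3)4 (2 mol%) with morpholine in THF at room temperature then cleaves only the 7-O-geranyl ether, because zerovalent palladium ionises the ether of the far more acidic 7-phenol first. This gives (2S)-4'-O-geranylnaringenin F5. F5 is irradiated as in step 3, without the fluoride treatment, and comes back to the route at 6.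

**Further compounds**

F1 | step 3 | (2S)-7-O-TBS-3'-(pinacolboryl)naringenin | CC1(C)OB(OC1(C)C)c1cc(ccc1O)[C@@H]1CC(=O)c2c(O)cc(O[Si](C)(C)C(C)(C)C)cc2O1
F2 | step 3 | geranyl methyl carbonate | CC(C)=CCC/C(C)=C/COC(=O)OC
F3 | step 2 | geranyl bromide | CC(C)=CCC/C(C)=C/CBr
F4 | step 1 | (2S)-4',7-di-O-geranylnaringenin | CC(C)=CCC/C(C)=C/COc1ccc(cc1)[C@@H]1CC(=O)c2c(O)cc(OC/C=C(\C)CCC=C(C)C)cc2O1
F5 | step 1 | (2S)-4'-O-geranylnaringenin | CC(C)=CCC/C(C)=C/COc1ccc(cc1)[C@@H]1CC(=O)c2c(O)cc(O)cc2O1
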